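**Plan**

- Numbering: ring A is the cyclohexenedione (C1 bears CH3 and the ester oxygen, C2 and C6 are ketones, C3=C4 carries OCH3 on C4, C5 bears CH3 and the CH2 bridge); ring B is the aminodienone (C1' at the bridge, C2' OCH3, C3' acyl, C4' NH2, C5' carbinol, C6' ketone).
- Cuts, last-formed bond first: C4'–N (ammonia on a C4' methoxy dienone), C5'–O (hydroxylative dearomatisation of a ring B phenol), the C3' acyl bond (Friedel–Crafts), the C1 ester, then C5–C6 and C1–C2 of ring A (key step), then the C2–C5 chain back to a ring B benzaldehyde.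
- Enabling feature: C1 of ring A with its CH3, its O and the C6 ketone is a lactic acid unit, and C1 is flanked by the C2 carbonyl of the vinylogous ester C2–C3=C4(OCH3), whose γ-carbon C5 can close onto C6.
- Forward order: ring B arene first (benzyl-protected salicylaldehyde), chain extension to the (E)-β-methoxy-enoyl chloride, ring A by annulation on the lactic acid dioxolanone, then O-acylation, C-acylation, debenzylation, dearomatisation of ring B and amination.
- Stereochemistry: C1 from (S)-lactic acid through its pivalaldehyde acetal; C5 in the ring closure (arylmethyl trans to the C1 oxygen); both sec-butyl centres from (R)-2-methylbutanoic acid; C5' from a chiral iodyl reagent.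

Key step: step 12

Assumption: the sense of asymmetric induction of the oxazoline iodyl reagent on this hexasubstituted phenol cannot be predicted, so the reagent in step 16 is defined as the enantiomer that gives 5'R.

**Route**

Step 1
Reactants: 1 (S)-lactic acid; 2 pivalaldehyde (2,2-dimethylpropanal)
Product: 3 (2S,5S)-2-tert-butyl-5-methyl-1,3-dioxolan-4-one (cis)
Conditions: TsOH·H2O (cat.), H2SO4 (cat.), pentane, reflux, Dean–Stark; crystallisation from pentane–Et2O, −78 °C
Reagents that add atoms: none
Why: Acid-catalysed acetalisation with azeotropic removal of water should give mainly the cis acetal, whose new acetal centre (2S) is set under thermodynamic control by the lactate centre and which is purified by low-temperature crystallisation.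

Step 2
Reactants: 4 (R)-2-methylbutanoic acid
Product: 5 (R)-2-methylbutanoyl chloride
Conditions: (COCl)2, DMF (cat.), CH2Cl2, 0 °C to rt
Reagents that add atoms: oxalyl chloride, O=C(Cl)C(=O)Cl
Why: Acid chloride formation through the chloroiminium intermediate is mild enough at 0 °C to leave the α-stereocentre untouched.

Step 3
Reactants: 6 2-hydroxy-4,6-dimethoxybenzaldehyde
Product: 7 3,5-dimethoxy-2-methylphenol
Conditions: H2, Pd/C, AcOH, rt
Reagents that add atoms: none
Why: Catalytic hydrogenolysis of an electron-rich aromatic aldehyde through its benzylic alcohol is a standard route to an aryl methyl group, and the ortho-hydroxyl and the two methoxy groups speed the loss of the benzylic oxygen.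

Step 4
Reactants: 7 3,5-dimethoxy-2-methylphenol
Product: 8 2-hydroxy-4,6-dimethoxy-3-methylbenzaldehyde
Conditions: MgCl2, Et3N, (CH2O)n, THF, reflux; then 1 M HCl
Reagents that add atoms: paraformaldehyde (as formaldehyde), C=O
Why: The magnesium phenoxide-directed ortho-formylation (Casnati–Skattebøl reaction) delivers formaldehyde only next to the phenol, here the single free ortho carbon, and a second equivalent of formaldehyde oxidises the hydroxymethyl group by hydride transfer.

Step 5
Reactants: 8 2-hydroxy-4,6-dimethoxy-3-methylbenzaldehyde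
Product: 9 2-(benzyloxy)-4,6-dimethoxy-3-methylbenzaldehyde
Conditions: BnBr, K2CO3, DMF, 60 °C
Reagents that add atoms: benzyl bromide, BrCc1ccccc1
Why: Williamson ether synthesis on the only phenol, which is hydrogen-bonded to the aldehyde but is alkylated readily in DMF.

Step 6
Reactants: 9 2-(benzyloxy)-4,6-dimethoxy-3-methylbenzaldehyde
Product: 10 methyl (E)-3-[2-(benzyloxy)-4,6-dimethoxy-3-methylphenyl]-2-methylprop-2-enoate
Conditions: (MeO)2P(O)CH(CH3)CO2Me, NaH, THF, 0 °C to reflux
Reagents that add atoms: trimethyl 2-phosphonopropionate, COC(=O)C(C)P(=O)(OC)OC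
Why: Horner–Wadsworth–Emmons olefination with the reactive phosphonate anion should overcome the two ortho substituents of the aldehyde, and the alkene geometry (E expected) is of no consequence because the double bond is reduced next.

Step 7
Reactants: 10 methyl (E)-3-[2-(benzyloxy)-4,6-dimethoxy-3-methylphenyl]-2-methylprop-2-enoate
Product: 12 3-[2-(benzyloxy)-4,6-dimethoxy-3-methylphenyl]-2-methylpropanoic acid (racemic), via saturated methyl ester 11 (not isolated)
Conditions: NaBH4, NiCl2·6H2O (0.2 equiv), MeOH–THF, 0 °C to rt; then LiOH, H2O, 50 °C; 1 M HCl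
Reagents that add atoms: lithium hydroxide, [Li+].[OH-]
Why: Nickel boride conjugate reduction of the cinnamate should leave the aryl benzyl ether intact and hydroxide then saponifies the ester in the same flask, the new centre being racemic and erased later in the dienolate of step 12.

Step 8
Reactants: 12 3-[2-(benzyloxy)-4,6-dimethoxy-3-methylphenyl]-2-methylpropanoic acid
Product: 15 methyl 5-[2-(benzyloxy)-4,6-dimethoxy-3-methylphenyl]-4-methyl-3-oxopentanoate (racemic), via acyl imidazolide 13 (not isolated), via acylmalonic half ester 14 (not isolated)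
Conditions: CDI, THF, rt; then KO2CCH2CO2Me, MgCl2, Et3N, THF–MeCN, rt to 40 °C; 1 M HCl
Reagents that add atoms: potassium methyl malonate, [K+].[O-]C(=O)CC(=O)OC
Why: Masamune–Brooks homologation, in which the acyl imidazolide is C-acylated by the magnesium malonate half ester and the adduct loses CO2, gives the β-keto ester under nearly neutral conditions.

Step 9
Reactants: 15 methyl 5-[2-(benzyloxy)-4,6-dimethoxy-3-methylphenyl]-4-methyl-3-oxopentanoate
Product: 17 methyl (E)-5-[2-(benzyloxy)-4,6-dimethoxy-3-methylphenyl]-3-methoxy-4-methylpent-2-enoate (racemic), via dimethyl ketal 16 (not isolated)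
Conditions: HC(OMe)3, H2SO4 (cat.), MeOH, rt to 50 °C
Reagents that add atoms: trimethyl orthoformate, COC(OC)OC
Why: Acid-catalysed ketalisation followed by loss of methanol towards the ester should give the conjugated (E)-enol ether under thermodynamic control, as with simple β-keto esters, which fixes the position of the ring A methoxy group before the ring exists.

Step 10
Reactants: 17 methyl (E)-5-[2-(benzyloxy)-4,6-dimethoxy-3-methylphenyl]-3-methoxy-4-methylpent-2-enoate
Product: 18 (E)-5-[2-(benzyloxy)-4,6-dimethoxy-3-methylphenyl]-3-methoxy-4-methylpent-2-enoic acid (racemic)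
Conditions: LiOH, THF–MeOH–H2O, 60 °C; cold 1 M HCl to pH 3–4
Reagents that add atoms: lithium hydroxide, [Li+].[OH-]
Why: Saponification of a β-alkoxy acrylate is slow but clean on warming, and brief cold acidification should spare the enol ether.

Step 11
Reactants: 18 (E)-5-[2-(benzyloxy)-4,6-dimethoxy-3-methylphenyl]-3-methoxy-4-methylpent-2-enoic acid
Product: 19 (E)-5-[2-(benzyloxy)-4,6-dimethoxy-3-methylphenyl]-3-methoxy-4-methylpent-2-enoyl chloride (racemic, used crude)
Conditions: 1-chloro-N,N,2-trimethylprop-1-en-1-amine, CH2Cl2, 0 °C to rt; evaporation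
Reagents that add atoms: 1-chloro-N,N,2-trimethylprop-1-en-1-amine, CC(C)=C(Cl)N(C)C
Why: Chlorination of the acid with the α-chloroenamine proceeds under neutral conditions without HCl or a chloroiminium electrophile, which spares the enol ether and the electron-rich arene.

Step 12
Reactants: 3 (2S,5S)-2-tert-butyl-5-methyl-1,3-dioxolan-4-one; 19 (E)-5-[2-(benzyloxy)-4,6-dimethoxy-3-methylphenyl]-3-methoxy-4-methylpent-2-enoyl chloride
Product: 21 (2R,6R)-6-{[2-(benzyloxy)-4,6-dimethoxy-3-methylphenyl]methyl}-2-hydroxy-5-methoxy-2,6-dimethylcyclohex-4-ene-1,3-dione (C1 R and C5 R in ring A locants), via acyl dioxolanone 20 (not isolated)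
Conditions: 3 (1.2 equiv), LiN(CHMe2)2, THF, −78 °C; enolate transferred onto 19 in THF, −78 °C; then LiN(SiMe3)2, −78 to −20 °C; AcOH, −78 °C
Reagents that add atoms: none
Why: Proposed new method: the lithium enolate of 3 should be C-acylated by 19 on the face anti to the tert-butyl group, which forms C1–C2 with retention of the lactate configuration and gives 20; LiN(SiMe3)2 then removes the only acidic proton left, the γ-H at C5 (C1 is quaternary), the dienolate attacks the lactone carbonyl C6 through C5, and the tetrahedral intermediate collapses with loss of pivalaldehyde to the C1 alkoxide of 21. The closest known reaction types are the acylation and aldol addition of lactic acid dioxolanone enolates with self-regeneration of the stereocentre, the acylation of carbanions by dioxolanones with release of the acetal carbonyl compound, and the Dieckmann-type γ-acylation of dienolates of β-alkoxy enones; their union in one flask on one substrate is untested. Ring A closes in a 6-(enolendo)-exo-trig mode, whereas closure through the α-carbon C3 would need a four-membered ring. C1 is controlled by the acetal centre of 3; C5 is controlled in the ring closure, because allylic strain should put the methyl group on the inside of the U-shaped dienolate and this inside group is expected to pass the ring oxygen of the dioxolanone and not the angular C1 methyl, which leaves the arylmethyl group trans to the C1 oxygen (5R), and because the racemic centre of 19 becomes planar in the dienolate both epimers of 20 converge. The step needs C- over O-acylation, which the lithium counter-ion, THF and −78 °C should favour, and it needs the (E)-enol ether fixed in 19 so that C5 can reach C6.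

Step 13
Reactants: 21 (2R,6R)-6-{[2-(benzyloxy)-4,6-dimethoxy-3-methylphenyl]methyl}-2-hydroxy-5-methoxy-2,6-dimethylcyclohex-4-ene-1,3-dione; 5 (R)-2-methylbutanoyl chloride
Product: 22 (1R,5R)-5-{[2-(benzyloxy)-4,6-dimethoxy-3-methylphenyl]methyl}-4-methoxy-1,5-dimethyl-2,6-dioxocyclohex-3-en-1-yl (2R)-2-methylbutanoate
Conditions: pyridine, DMAP (cat.), CH2Cl2, 0 °C to rt
Reagents that add atoms: none
Why: DMAP-catalysed acylation of the tertiary alcohol, made more acidic by its two flanking ketones, should proceed without a base strong enough to cause an α-ketol shift or to form the ketene from 5, so no stereocentre is touched.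

Step 14
Reactants: 22 (1R,5R)-5-{[2-(benzyloxy)-4,6-dimethoxy-3-methylphenyl]methyl}-4-methoxy-1,5-dimethyl-2,6-dioxocyclohex-3-en-1-yl (2R)-2-methylbutanoate; 5 (R)-2-methylbutanoyl chloride
Product: 23 (1R,5R)-5-({2-(benzyloxy)-4,6-dimethoxy-3-methyl-5-[(2R)-2-methylbutanoyl]phenyl}methyl)-4-methoxy-1,5-dimethyl-2,6-dioxocyclohex-3-en-1-yl (2R)-2-methylbutanoate
Conditions: SnCl4, CH2Cl2, −40 to 0 °C
Reagents that add atoms: none
Why: Friedel–Crafts acylation at C3', the only free ring position and one activated by two ortho and one para alkoxy group, should need only a mild Lewis acid at low temperature, which keeps the benzyl ether, ring A and the α-stereocentre of the acyl group intact.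

Step 15
Reactants: 23 (1R,5R)-5-({2-(benzyloxy)-4,6-dimethoxy-3-methyl-5-[(2R)-2-methylbutanoyl]phenyl}methyl)-4-methoxy-1,5-dimethyl-2,6-dioxocyclohex-3-en-1-yl (2R)-2-methylbutanoate
Product: 24 (1R,5R)-5-({2-hydroxy-4,6-dimethoxy-3-methyl-5-[(2R)-2-methylbutanoyl]phenyl}methyl)-4-methoxy-1,5-dimethyl-2,6-dioxocyclohex-3-en-1-yl (2R)-2-methylbutanoate
Conditions: H2 (1 atm), Pd/C, EtOAc, rt
Reagents that add atoms: none
Why: Hydrogenolysis of the aryl benzyl ether over Pd/C should be much faster than reduction of the hindered β-methoxy enone or of the twisted aryl ketone, and the neutral medium keeps the freed phenol from adding to the ring A enone.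

Step 16
Reactants: 24 (1R,5R)-5-({2-hydroxy-4,6-dimethoxy-3-methyl-5-[(2R)-2-methylbutanoyl]phenyl}methyl)-4-methoxy-1,5-dimethyl-2,6-dioxocyclohex-3-en-1-yl (2R)-2-methylbutanoate
Product: 25 (1R,5R)-5-({(5R)-5-hydroxy-2,4-dimethoxy-5-methyl-3-[(2R)-2-methylbutanoyl]-6-oxocyclohexa-1,3-dien-1-yl}methyl)-4-methoxy-1,5-dimethyl-2,6-dioxocyclohex-3-en-1-yl (2R)-2-methylbutanoate
Conditions: 2-(2-iodylphenyl)-4-isopropyl-4,5-dihydrooxazole (whichever enantiomer leads to 5'R), THF, 0 °C to rt; then TFA, H2O
Reagents that add atoms: 2-(2-iodylphenyl)-4-isopropyl-4,5-dihydrooxazole (configuration not encoded in the SMILES), CC(C)C1COC(c2ccccc2I(=O)=O)=N1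
Why: Hydroxylative phenol dearomatisation by an iodyl arene (pentavalent iodine), in which the phenol binds to iodine and oxygen is passed to the less hindered ortho carbon C5' that bears the methyl group, should give the ortho-quinol, the chiral oxazoline being there to bias the face towards 5'R and any minor 5'S epimer being a diastereomer that is removed by chromatography.

Step 17
Reactants: 25 (1R,5R)-5-({(5R)-5-hydroxy-2,4-dimethoxy-5-methyl-3-[(2R)-2-methylbutanoyl]-6-oxocyclohexa-1,3-dien-1-yl}methyl)-4-methoxy-1,5-dimethyl-2,6-dioxocyclohex-3-en-1-yl (2R)-2-methylbutanoate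
Product: 26 Gilluone B, (1R,5R)-5-({(5R)-4-amino-5-hydroxy-2-methoxy-5-methyl-3-[(2R)-2-methylbutanoyl]-6-oxocyclohexa-1,3-dien-1-yl}methyl)-4-methoxy-1,5-dimethyl-2,6-dioxocyclohex-3-en-1-yl (2R)-2-methylbutanoate
Conditions: NH3 (2 equiv, 0.5 M in 1,4-dioxane), THF, −20 to 0 °C
Reagents that add atoms: ammonia, N
Why: Addition–elimination of ammonia on a vinylogous ester should take place at C4', the most electrophilic enol ether carbon because it is β to the side-chain ketone and δ to the ring ketone, and gives the hydrogen-bonded vinylogous amide, while the singly activated and hindered C4 methoxy enone of ring A and the tertiary ester should react more slowly.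

**Compound list**

1 | (S)-lactic acid | C[C@H](O)C(=O)O | starting material
2 | pivalaldehyde | CC(C)(C)C=O | starting material
3 | (2S,5S)-2-tert-butyl-5-methyl-1,3-dioxolan-4-one | C[C@@H]1O[C@H](C(C)(C)C)OC1=O | intermediate
4 | (R)-2-methylbutanoic acid | CC[C@@H](C)C(=O)O | starting material
5 | (R)-2-methylbutanoyl chloride | CC[C@@H](C)C(=O)Cl | intermediate
6 | 2-hydroxy-4,6-dimethoxybenzaldehyde | O=Cc1c(O)cc(OC)cc1OC | starting material
7 | 3,5-dimethoxy-2-methylphenol | Cc1c(O)cc(OC)cc1OC | intermediate
8 | 2-hydroxy-4,6-dimethoxy-3-methylbenzaldehyde | O=Cc1c(O)c(C)c(OC)cc1OC | intermediate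
9 | 2-(benzyloxy)-4,6-dimethoxy-3-methylbenzaldehyde | O=Cc1c(OCc2ccccc2)c(C)c(OC)cc1OC | intermediate
10 | methyl (E)-3-[2-(benzyloxy)-4,6-dimethoxy-3-methylphenyl]-2-methylprop-2-enoate | COC(=O)/C(C)=C/c1c(OCc2ccccc2)c(C)c(OC)cc1OC | intermediate
11 | methyl 3-[2-(benzyloxy)-4,6-dimethoxy-3-methylphenyl]-2-methylpropanoate (racemic, not isolated) | COC(=O)C(C)Cc1c(OCc2ccccc2)c(C)c(OC)cc1OC | intermediate
12 | 3-[2-(benzyloxy)-4,6-dimethoxy-3-methylphenyl]-2-methylpropanoic acid (racemic) | OC(=O)C(C)Cc1c(OCc2ccccc2)c(C)c(OC)cc1OC | intermediate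
13 | 1-{3-[2-(benzyloxy)-4,6-dimethoxy-3-methylphenyl]-2-methylpropanoyl}imidazole (not isolated) | O=C(C(C)Cc1c(OCc2ccccc2)c(C)c(OC)cc1OC)n1ccnc1 | intermediate
14 | 5-[2-(benzyloxy)-4,6-dimethoxy-3-methylphenyl]-2-(methoxycarbonyl)-4-methyl-3-oxopentanoic acid (as its magnesium chelate, not isolated) | COC(=O)C(C(=O)O)C(=O)C(C)Cc1c(OCc2ccccc2)c(C)c(OC)cc1OC | intermediate
15 | methyl 5-[2-(benzyloxy)-4,6-dimethoxy-3-methylphenyl]-4-methyl-3-oxopentanoate (racemic) | COC(=O)CC(=O)C(C)Cc1c(OCc2ccccc2)c(C)c(OC)cc1OC | intermediate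
16 | methyl 5-[2-(benzyloxy)-4,6-dimethoxy-3-methylphenyl]-3,3-dimethoxy-4-methylpentanoate (not isolated) | COC(=O)CC(OC)(OC)C(C)Cc1c(OCc2ccccc2)c(C)c(OC)cc1OC | intermediate
17 | methyl (E)-5-[2-(benzyloxy)-4,6-dimethoxy-3-methylphenyl]-3-methoxy-4-methylpent-2-enoate (racemic) | COC(=O)/C=C(/OC)C(C)Cc1c(OCc2ccccc2)c(C)c(OC)cc1OC | intermediate
18 | (E)-5-[2-(benzyloxy)-4,6-dimethoxy-3-methylphenyl]-3-methoxy-4-methylpent-2-enoic acid (racemic) | OC(=O)/C=C(/OC)C(C)Cc1c(OCc2ccccc2)c(C)c(OC)cc1OC | intermediate
19 | (E)-5-[2-(benzyloxy)-4,6-dimethoxy-3-methylphenyl]-3-methoxy-4-methylpent-2-enoyl chloride (racemic) | O=C(Cl)/C=C(/OC)C(C)Cc1c(OCc2ccccc2)c(C)c(OC)cc1OC | intermediate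
20 | (2S,5R)-5-{(E)-5-[2-(benzyloxy)-4,6-dimethoxy-3-methylphenyl]-3-methoxy-4-methylpent-2-enoyl}-2-tert-butyl-5-methyl-1,3-dioxolan-4-one (both epimers at the side-chain methyl carbon, not isolated) | C[C@]1(C(=O)/C=C(/OC)C(C)Cc2c(OCc3ccccc3)c(C)c(OC)cc2OC)O[C@H](C(C)(C)C)OC1=O | intermediate
21 | (2R,6R)-6-{[2-(benzyloxy)-4,6-dimethoxy-3-methylphenyl]methyl}-2-hydroxy-5-methoxy-2,6-dimethylcyclohex-4-ene-1,3-dione | O[C@]1(C)C(=O)C=C(OC)[C@@](C)(Cc2c(OCc3ccccc3)c(C)c(OC)cc2OC)C1=O | intermediate
22 | (1R,5R)-5-{[2-(benzyloxy)-4,6-dimethoxy-3-methylphenyl]methyl}-4-methoxy-1,5-dimethyl-2,6-dioxocyclohex-3-en-1-yl (2R)-2-methylbutanoate | CC[C@@H](C)C(=O)O[C@]1(C)C(=O)C=C(OC)[C@@](C)(Cc2c(OCc3ccccc3)c(C)c(OC)cc2OC)C1=O | intermediate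
23 | (1R,5R)-5-({2-(benzyloxy)-4,6-dimethoxy-3-methyl-5-[(2R)-2-methylbutanoyl]phenyl}methyl)-4-methoxy-1,5-dimethyl-2,6-dioxocyclohex-3-en-1-yl (2R)-2-methylbutanoate | CC[C@@H](C)C(=O)O[C@]1(C)C(=O)C=C(OC)[C@@](C)(Cc2c(OCc3ccccc3)c(C)c(OC)c(C(=O)[C@H](C)CC)c2OC)C1=O | intermediate
24 | (1R,5R)-5-({2-hydroxy-4,6-dimethoxy-3-methyl-5-[(2R)-2-methylbutanoyl]phenyl}methyl)-4-methoxy-1,5-dimethyl-2,6-dioxocyclohex-3-en-1-yl (2R)-2-methylbutanoate | CC[C@@H](C)C(=O)O[C@]1(C)C(=O)C=C(OC)[C@@](C)(Cc2c(O)c(C)c(OC)c(C(=O)[C@H](C)CC)c2OC)C1=O | intermediate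
25 | (1R,5R)-5-({(5R)-5-hydroxy-2,4-dimethoxy-5-methyl-3-[(2R)-2-methylbutanoyl]-6-oxocyclohexa-1,3-dien-1-yl}methyl)-4-methoxy-1,5-dimethyl-2,6-dioxocyclohex-3-en-1-yl (2R)-2-methylbutanoate | CC[C@@H](C)C(=O)O[C@]1(C)C(=O)C=C(OC)[C@@](C)(CC2=C(OC)C(C(=O)[C@H](C)CC)=C(OC)[C@@](C)(O)C2=O)C1=O | intermediate
26 | Gilluone B | CC[C@@H](C)C(=O)O[C@]1(C)C(=O)C=C(OC)[C@@](C)(CC2=C(OC)C(C(=O)[C@H](C)CC)=C(N)[C@@](C)(O)C2=O)C1=O | target

**Step count and risks**

Total: 17 steps. Longest linear sequence: 15 steps (steps 3 to 17, from 6); steps 1 and 2 supply 3 and 5.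

Steps most likely to fail:

1. Step 12. The enolate of 3 is short-lived and may be acylated on oxygen or may deprotonate 20 before all of 19 is consumed. In the second stage the dienolate may close with incomplete facial control at C5, or the C1 alkoxide may undergo ring contraction on warming. The fallback sets out from 17 and 3 and comes back to the route at 20. Reduction of 17 with (Me2CHCH2)2AlH in CH2Cl2 at −78 °C should give (E)-5-[2-(benzyloxy)-4,6-dimethoxy-3-methylphenyl]-3-methoxy-4-methylpent-2-en-1-ol F1, and MnO2 in CH2Cl2 should oxidise it to (E)-5-[2-(benzyloxy)-4,6-dimethoxy-3-methylphenyl]-3-methoxy-4-methylpent-2-enal F2. Aldol addition of the lithium enolate of 3 to F2 at −78 °C, the best established reaction of this enolate and again anti to the tert-butyl group, should give (2S,5R)-5-{(E)-5-[2-(benzyloxy)-4,6-dimethoxy-3-methylphenyl]-1-hydroxy-3-methoxy-4-methylpent-2-en-1-yl}-2-tert-butyl-5-methyl-1,3-dioxolan-4-one F3 as carbinol epimers. Dess–Martin periodinane buffered with NaHCO3 should oxidise both epimers to 20, which is now isolated and treated alone with LiN(SiMe3)2 to give 21. The C1–C2 bond then no longer rests on an acylation, and the ring closure can be examined without acid chloride, LiCl or free amine in the flask; the closure itself is still the second stage of step 12.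

2. Step 16. The chiral ligand on iodine may discriminate poorly between the two faces of C5', and some oxygen may be delivered to the other ortho carbon C1'. The fallback sets out from 24 and comes back at 25. Reagent control is given up: stabilised 2-iodoxybenzoic acid (SIBX) in THF followed by TFA, the reagent established for fully substituted acyl dimethoxy phenols of this kind, should give 25 together with its C5' epimer, (1R,5R)-5-({(5S)-5-hydroxy-2,4-dimethoxy-5-methyl-3-[(2R)-2-methylbutanoyl]-6-oxocyclohexa-1,3-dien-1-yl}methyl)-4-methoxy-1,5-dimethyl-2,6-dioxocyclohex-3-en-1-yl (2R)-2-methylbutanoate F4. Because ring A and both side chains are already single enantiomers, 25 and its epimer are diastereomers and are separated by chromatography; 25 goes on to step 17.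

3. Step 17. Ammonia may also attack the C4 methoxy enone of ring A or the C2' enol ether, may cleave the tertiary ester, or may act as a base and set off an α-ketol ring contraction of ring B. The fallback sets out from 25 and comes back at 26. One equivalent of 2,4,6-trimethoxybenzylamine in CH2Cl2 at 0 °C, a primary amine that can be dosed exactly and is too bulky to cleave the tertiary ester, should give (1R,5R)-5-({(5R)-5-hydroxy-2-methoxy-5-methyl-3-[(2R)-2-methylbutanoyl]-6-oxo-4-[(2,4,6-trimethoxybenzyl)amino]cyclohexa-1,3-dien-1-yl}methyl)-4-methoxy-1,5-dimethyl-2,6-dioxocyclohex-3-en-1-yl (2R)-2-methylbutanoate F5. TFA with Et3SiH in CH2Cl2 at 0 °C should then remove the acid-labile benzylic group from the amide-like nitrogen and give 26.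

**Further compounds**

F1 | step 12 | (E)-5-[2-(benzyloxy)-4,6-dimethoxy-3-methylphenyl]-3-methoxy-4-methylpent-2-en-1-ol | OC/C=C(/OC)C(C)Cc1c(OCc2ccccc2)c(C)c(OC)cc1OC
F2 | step 12 | (E)-5-[2-(benzyloxy)-4,6-dimethoxy-3-methylphenyl]-3-methoxy-4-methylpent-2-enal | O=C/C=C(/OC)C(C)Cc1c(OCc2ccccc2)c(C)c(OC)cc1OC
F3 | step 12 | (2S,5R)-5-{(E)-5-[2-(benzyloxy)-4,6-dimethoxy-3-methylphenyl]-1-hydroxy-3-methoxy-4-methylpent-2-en-1-yl}-2-tert-butyl-5-methyl-1,3-dioxolan-4-one | C[C@]1(C(O)/C=C(/OC)C(C)Cc2c(OCc3ccccc3)c(C)c(OC)cc2OC)O[C@H](C(C)(C)C)OC1=O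
F4 | step 16 | (1R,5R)-5-({(5S)-5-hydroxy-2,4-dimethoxy-5-methyl-3-[(2R)-2-methylbutanoyl]-6-oxocyclohexa-1,3-dien-1-yl}methyl)-4-methoxy-1,5-dimethyl-2,6-dioxocyclohex-3-en-1-yl (2R)-2-methylbutanoate | CC[C@@H](C)C(=O)O[C@]1(C)C(=O)C=C(OC)[C@@](C)(CC2=C(OC)C(C(=O)[C@H](C)CC)=C(OC)[C@](C)(O)C2=O)C1=O
F5 | step 17 | (1R,5R)-5-({(5R)-5-hydroxy-2-methoxy-5-methyl-3-[(2R)-2-methylbutanoyl]-6-oxo-4-[(2,4,6-trimethoxybenzyl)amino]cyclohexa-1,3-dien-1-yl}methyl)-4-methoxy-1,5-dimethyl-2,6-dioxocyclohex-3-en-1-yl (2R)-2-methylbutanoate | CC[C@@H](C)C(=O)O[C@]1(C)C(=O)C=C(OC)[C@@](C)(CC2=C(OC)C(C(=O)[C@H](C)CC)=C(NCc3c(OC)cc(OC)cc3OC)[C@@](C)(O)C2=O)C1=O
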